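**Assumptions**

- Numbering: the target's fluorene-type locants (C1–C9a; bridge carbons C10, C11, C12; prenyl C1′–C5′) are used for the corresponding atoms of every intermediate.
- Sense of induction in step 4: the cinchona catalyst is used as the pseudo-enantiomer that delivers the C4a configuration of the target.
- Compounds 1, 5 and 7 are catalogue chemicals.

## Structural features

The target 20 is tetracyclic. Ring A is a cyclohex-2-ene-1,4-dione (C1=O, C2=C3, C4=O, C4a, C9a), fused through C4a–C9a to a five-membered ring B (C4a, C4b, C8a, C9, C9a) that carries the hydroquinone ring C (C4b–C8a, OH on C5 and C8). A propeno bridge C10H2–C11(CH3)=C12H joins C4a to C9 and closes ring D (C4a, C10, C11, C12, C9, C9a), so C4a and C9 are bridgeheads of a benzo-fused bicyclo[3.2.1]octadiene whose one-carbon bridge C9a also bears the prenyl group. The three stereocentres are contiguous: C4a (quaternary), C9a (quaternary) and C9 (H). C4a and C9 are tied together by the bridge, so the only free relative element is at C9a, where the C1 carbonyl is syn to the benzo bridge and the prenyl group syn to the propeno bridge (4aR,9R,9aS). Ring A is therefore cis-fused to ring B but trans-disposed on ring D, so the skeleton is not the direct suprafacial adduct of a diene with a ring A double bond. Fragile groups are the enedione (Michael acceptor, easily reduced), the air-sensitive hydroquinone, the acid-sensitive prenyl alkene and the allylic-benzylic C9–H; no stereocentre is epimerisable, so each must be made correctly. The real difficulty is the vicinal quaternary pair C4a–C9a inside the bridged bicycle, together with the facial sense at C9a. The key step exploits the 1,3-relationship of C4a and C9 across C9a in ring B: with C9a as a ketone they are the α and α′ carbons of an indan-2-one (C4a further acidified by the C4 acyl group), and C10–C11(CH3)–C12 is the carbon skeleton of methacrolein, attached by Michael addition at C4a and aldol addition at C9.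

## Logic of the disconnections

20 ⇒ 19 ⇒ 18. No C–C bond is cut; the two ring C O–H bonds become O–CH3 bonds, reached through the quinone 19. A free hydroquinone would not survive the enolate, ylide and divalent palladium steps. The gain is a robust arene from step 1 on. The demand is a final oxidation/reduction pair that leaves the ring A enedione and both trisubstituted alkenes alone.

18 ⇒ 16. The C2=C3 double bond is taken back to a single bond. A saturated 1,4-dione tolerates the silane, ylide and carbene-catalyst steps; the enedione does not. Because C4a and C9a are quaternary, both ketones of 16 can enolise only toward C2/C3, so the desaturation has one possible outcome.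

16 ⇒ 15 ⇒ 14. The C2′=C3′ bond of the prenyl group is cut to a C2′ aldehyde, which is traced to a thioester. This makes C1′ the α-carbon of a conjugate acceptor, which is what the ring A closure needs. The demand is thioester-selective reduction beside two ketones and aldehyde-selective olefination.

14 ⇒ 13. The C1–C9a bond is cut. Ring A opens, and the second quaternary carbon and the last stereocentre disappear. What remains is an exocyclic C9a=C1′ enethioate and a C1 aldehyde tethered through C4. The demand is that an acyl-anion equivalent adds to C9a from the benzo side.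

13 ⇒ 12 ⇒ 11. The C9a=C1′ bond is cut back to a bridging C9a ketone and the C1 aldehyde is masked as its dimethyl acetal. C9a is now a ketone flanked by C4a and C9, the retron for the key step. The demand is olefination of the strained C9a ketone in preference to the enolisable C4 ketone.

11 ⇒ 9 ⇒ 6 + 7 (key disconnection). The C11=C12 double bond is hydrated to the C12 carbinol, then C9–C12 and C4a–C10 are cut. Ring D and the seven-membered ring of the bicyclo[3.2.1] core open, and C4a and C9 cease to be stereocentres. The precursors are the achiral, flat diketone 6 and the four-carbon enal 7. The demand is an enantioselective C4a–C10 bond formation followed by aldolisation through C9 only. In one sentence: a catalytic enantioselective Michael/aldol α,α′-annulation of 6 with 7 builds the bridged core.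

6 ⇒ 4 + 5. The C4–C4a bond is cut (acylation of a ketone enolate). Since 4 is symmetric, either α-carbon gives the same product. The acyl chain brings C1–C4 of ring A at the correct oxidation level, with C1 masked.

4 ⇒ 2 ⇒ 1. The C9a carbonyl carbon is removed together with its bonds to C4a and C9 (a carbonyl 1,1-dianion equivalent joined to two benzylic halides), and the C–Br bonds are traced to the methyl groups of 1.

## Other disconnections considered

Alternative 1: This is the first idea that comes to mind, reading 20 as a prenylquinone dimer. Cut C9–C9a and C4a–C10 as a Diels–Alder pair and C4a–C4b as a conjugate addition. Forward: endo Diels–Alder reaction of 2-prenyl-1,4-benzoquinone A1 with (E)-1,4-dimethoxy-2-(3-methylbuta-1,3-dienyl)benzene A2 gives the cis-fused adduct A3; oxidation of its aryl ring to the quinone and intramolecular Michael addition of the C4a enol to C4b follow. The endo rule would set C9 against C9a correctly and enolisation resets C4a, so the stereochemical logic is sound. The weakness is the cycloaddition. Dienes add to 2-alkylbenzoquinones at the unsubstituted double bond, so the addition that creates quaternary C9a is the disfavoured one and would need a blocking group or a surrogate dienophile with later adjustment. An enantioselective version at this hindered site with an electron-rich, oxidisable diene is a further demand. The chosen plan makes both quaternary carbons at positions where the site of attack is unambiguous.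

Alternative 2: Cut only C4a–C10 and treat ring A as a dearomatised hydroquinone. Forward key step: palladium-catalysed intramolecular allylic dearomatisation of the fluoren-4-ol A4, whose C9 carries a (Z)-allylic carbonate, gives the bridged dienone A5. The acidic, configurationally labile C9–H would allow a dynamic kinetic resolution. Enol ether hydrolysis and C-prenylation at C9a would follow. The precursor is flat and the key step stereoconvergent, but the last bond made at C9a would be the one to the prenyl group. An electrophile should approach the C9a enolate from the more open benzo side, which in 20 must hold C1, so the C9a epimer is expected. In addition, the C9–H acidity that makes the resolution dynamic also favours vinylogous E1cB loss of the carbonate from A4. The chosen plan turns the same facial bias to advantage by making the C9a–C1 bond last.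

Alternative 3: Cut C9–C9a and C4a–C10 intramolecularly from the biaryl quinone A6, with C4a–C4b already in place. Forward key step: crossed [2+2] photocycloaddition of the ring A C4a=C9a bond to the styrenic C9=C12 bond, then strain-driven vinylcyclobutane-to-cyclohexene ring expansion. Both new bonds to ring A form on the same face of C4a=C9a, so ring D rather than ring B ends cis-fused to ring A. By the structural analysis this is the C9a epimer A7 of 18, not 18. Competing n,π* quinone chemistry (carbonyl–alkene cycloaddition, hydrogen abstraction from the prenyl group) and a tetra-ortho-substituted biaryl precursor add to the cost. The chosen plan sets C9a by a ground-state addition whose facial preference matches the target.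

Key step: step 4

## Route

Step 1
Reactants: 1 1,4-dimethoxy-2,3-dimethylbenzene
Product: 2 2,3-bis(bromomethyl)-1,4-dimethoxybenzene
Conditions: NBS (2.1 equiv), azobisisobutyronitrile (5 mol %), PhCF3, reflux
Reagents that add atoms: N-bromosuccinimide, O=C1CCC(=O)N1Br
Why: Wohl–Ziegler benzylic bromination; radical conditions in a non-polar solvent should favour the two benzylic methyl groups over the electron-rich ring. No stereocentre is formed.

Step 2
Reactants: 2 2,3-bis(bromomethyl)-1,4-dimethoxybenzene
Product: 4 4,7-dimethoxyindan-2-one, via tosyl isocyanide 3 (not isolated)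
Conditions: TosMIC (1.05 equiv), 40 % aq NaOH, n-Bu4NI (10 mol %), CH2Cl2, rt; then conc. HCl, Et2O, rt
Reagents that add atoms: tosylmethyl isocyanide, [C-]#[N+]CS(=O)(=O)c1ccc(C)cc1; water, O
Why: Phase-transfer double alkylation of TosMIC (a carbonyl 1,1-dianion equivalent) by the two benzylic bromides closes ring B; acid hydrolysis of the α-sulfonyl isocyanide releases the ketone, the future C9a.

Step 3
Reactants: 4 4,7-dimethoxyindan-2-one; 5 methyl 4,4-dimethoxybutanoate
Product: 6 1-(4,4-dimethoxybutanoyl)-4,7-dimethoxyindan-2-one
Conditions: NaH (2.5 equiv), 5 (3 equiv), THF, 0 °C to reflux, slow addition of 4; AcOH quench at 0 °C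
Reagents that add atoms: none
Why: Crossed Claisen condensation of the indanone enolate with the ester, driven by deprotonation of the product β-diketone; 4 is symmetric, so no regiochemical issue arises, and the acetal is untouched by base.

Step 4
Reactants: 6 1-(4,4-dimethoxybutanoyl)-4,7-dimethoxyindan-2-one; 7 methacrolein
Product: 9 4a-(4,4-dimethoxybutanoyl)-12-hydroxy-5,8-dimethoxy-11-methyl-4a,9-propano-bridged indan-9a-one (C11/C12 epimer mixture), via Michael adduct 8 (not isolated)
Conditions: 7 (2 equiv), 9-O-(phenanthren-9-yl)cupreine or 9-O-(phenanthren-9-yl)cupreidine (10 mol %, pseudo-enantiomer matched to the required C4a configuration), CH2Cl2, −20 °C; then DBU (0.2 equiv), 0 °C to rt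
Reagents that add atoms: none
Why: Domino Michael/aldol α,α′-annulation of a cyclic 1,3-diketone with an enal under bifunctional cinchona catalysis, a known route to bicyclo[3.2.1]octan-8-ones. The quinuclidine nitrogen deprotonates the enolised diketone 6 at C4a, its most acidic carbon (two carbonyls and the arene), and the hydrogen-bonded ion pair adds through C4a to the β-carbon of 7, which becomes C10, to give 8. C4a is created in this bond formation and its configuration is set by the catalyst, which blocks one face of the planar diketonate; the two pseudo-enantiomeric catalysts would give opposite configurations. Added DBU then enolises the only acidic position left on the ring ketone, benzylic C9, and this enolate adds to the C12 aldehyde in a 6-(enolexo)-exo-trig aldol that closes ring D and with it the seven-membered ring C4a–C4b–C8a–C9–C12–C11–C10 of the bicyclo[3.2.1] core. C9 can bond only on the face of ring B that already carries the C10 chain, so its configuration is dictated by C4a; C11 and C12 arise as epimer mixtures and are both erased in step 5. The step needs C-alkylation at C4a, aldolisation through C9 rather than C3, and no cleavage of the non-enolisable diketone: the acidity order C4a–H > C9–H2 >> C3–H2, the reversibility of the aldol and the absence of alkoxide or hydroxide should secure these.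

Step 5
Reactants: 9 bridged ketol (C11/C12 epimer mixture)
Product: 11 4a-(4,4-dimethoxybutanoyl)-5,8-dimethoxy-11-methyl-4a,9-propeno-bridged indan-9a-one (C11=C12), via mesylate 10 (not isolated)
Conditions: MsCl (1.5 equiv), Et3N (2 equiv), CH2Cl2, 0 °C; then DBU (3 equiv), toluene, 80 °C
Reagents that add atoms: none
Why: Sulfonylation and E2 elimination; the only β-hydrogens are on C11 and on bridgehead C9, and Bredt's rule forbids a C9=C12 alkene, so the double bond can form only at C11=C12. The epimer mixture converges on one alkene, and a mesylate cannot undergo retro-aldol.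

Step 6
Reactants: 11 bridged alkene diketone
Product: 12 S-ethyl 2-[4a-(4,4-dimethoxybutanoyl)-5,8-dimethoxy-11-methyl-4a,9-propeno-bridged indan-9a-ylidene]ethanethioate (E/Z mixture)
Conditions: (EtO)2P(O)CH2C(O)SEt (2 equiv), LiCl (2.5 equiv), DBU (2 equiv), MeCN, rt to 50 °C
Reagents that add atoms: S-ethyl 2-(diethoxyphosphoryl)ethanethioate, CCOP(=O)(OCC)CC(=O)SCC
Why: Horner–Wadsworth–Emmons olefination under mild LiCl/amine conditions; the bridging C9a ketone is angle-strained, cannot enolise and has its substituents tied back, whereas the C4 ketone is enolisable and neopentyl-like, so reaction is expected at C9a. The alkene geometry is irrelevant because C1′ becomes sp3 in step 8.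

Step 7
Reactants: 12 enethioate acetal
Product: 13 S-ethyl 2-[5,8-dimethoxy-11-methyl-4a-(4-oxobutanoyl)-4a,9-propeno-bridged indan-9a-ylidene]ethanethioate
Conditions: pyridinium p-toluenesulfonate (0.2 equiv), acetone/H2O 9:1, 45 °C
Reagents that add atoms: water, O
Why: Mild acetal hydrolysis; the weak acid is chosen to free the C1 aldehyde without Paal–Knorr cyclodehydration of the 1,4-ketoaldehyde and without touching the thioester.

Step 8
Reactants: 13 aldehyde enethioate
Product: 14 S-ethyl 2-[5,8-dimethoxy-11-methyl-1,4-dioxo-4a,9-propeno-bridged 1,2,3,4,4a,9a-hexahydrofluoren-9a-yl]ethanethioate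
Conditions: 2-(perfluorophenyl)-6,7-dihydro-5H-pyrrolo[2,1-c][1,2,4]triazol-2-ium tetrafluoroborate (20 mol %), i-Pr2NEt (20 mol %), toluene, 40 °C
Reagents that add atoms: none
Why: Intramolecular Stetter reaction: the carbene-derived acyl-anion equivalent of the C1 aldehyde adds to C9a, the β-carbon of the strained exocyclic enethioate, closing ring A (6-exo-trig) and creating the second quaternary centre. C9a should be attacked from the benzo side, the more open face of the one-carbon bridge (the propeno bridge and its C10 methylene lie closer beneath the other face); this puts the C1 carbonyl syn to the arene and the CH2C(O)SEt arm, the future prenyl group, syn to the propeno bridge. Both alkene isomers of 13 converge.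

Step 9
Reactants: 14 thioester dione
Product: 15 2-[5,8-dimethoxy-11-methyl-1,4-dioxo-4a,9-propeno-bridged 1,2,3,4,4a,9a-hexahydrofluoren-9a-yl]acetaldehyde
Conditions: Et3SiH (3 equiv), palladium on carbon (Pd/C, 10 wt % Pd, 5 mol %), acetone, rt
Reagents that add atoms: none
Why: Fukuyama reduction; the thioester is reduced to the aldehyde through an acyl–palladium hydride, leaving both ketones and the trisubstituted C11=C12 alkene untouched.

Step 10
Reactants: 15 aldehyde dione
Product: 16 5,8-dimethoxy-11-methyl-9a-prenyl-4a,9-propeno-bridged 2,3,4a,9a-tetrahydrofluorene-1,4-dione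
Conditions: i-PrPPh3I (1.3 equiv), n-BuLi (1.25 equiv), THF, 0 °C; then 15, −78 to 0 °C
Reagents that add atoms: isopropyltriphenylphosphonium iodide, CC(C)[P+](c1ccccc1)(c1ccccc1)c1ccccc1.[I-]
Why: Wittig olefination with the non-stabilised isopropylidene ylide completes the prenyl group; the aldehyde reacts far faster at low temperature than the two ketones, each flanked by a quaternary carbon.

Step 11
Reactants: 16 prenyl dione
Product: 18 5,8-dimethoxy-11-methyl-9a-prenyl-4a,9-propeno-bridged 4a,9a-dihydrofluorene-1,4-dione, via bis(silyl) dienol ether 17 (not isolated)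
Conditions: TMSOTf (2.5 equiv), Et3N (3.5 equiv), CH2Cl2, 0 °C; then Pd(OAc)2 (1.1 equiv), MeCN, rt
Reagents that add atoms: none
Why: Saegusa–Ito-type desaturation; both ketones can enolise only toward C2/C3, so any mono- or bis-silyl enol ether leads, after divalent palladium enolate formation and loss of the second silyl group or β-hydride, to the same C2=C3 enedione. The isolated trisubstituted alkenes are not engaged.

Step 12
Reactants: 18 enedione dimethyl ether
Product: 19 11-methyl-9a-prenyl-4a,9-propeno-bridged 4a,9a-dihydrofluorene-1,4,5,8-tetraone (ring C quinone)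
Conditions: (NH4)2Ce(NO3)6 (2.5 equiv), MeCN/H2O 4:1, 0 °C, 10 min
Reagents that add atoms: water, O
Why: Oxidative demethylation of the 1,4-dimethoxyarene by tetravalent cerium through the arene radical cation; electron-poor ring A and the isolated alkenes are not oxidised under these brief conditions.

Step 13
Reactants: 19 ring C quinone
Product: 20 (4aR,9R,9aS)-5,8-dihydroxy-11-methyl-9a-prenyl-4a,9-propeno-bridged 4a,9a-dihydrofluorene-1,4-dione
Conditions: Na2S2O4 (3 equiv), EtOAc/H2O, rt, 5 min, argon
Reagents that add atoms: none
Why: Dithionite reduces the benzoquinone to the hydroquinone almost instantly; the much less easily reduced ring A enedione should survive a short biphasic exposure. No stereocentre is affected.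

## Compound list

1 | 1,4-dimethoxy-2,3-dimethylbenzene | COc1ccc(OC)c(C)c1C | starting material
2 | 2,3-bis(bromomethyl)-1,4-dimethoxybenzene | COc1ccc(OC)c(CBr)c1CBr | intermediate
3 | 2-isocyano-4,7-dimethoxy-2-(4-methylbenzenesulfonyl)indane (not isolated) | COc1ccc(OC)c2c1CC(C2)([N+]#[C-])S(=O)(=O)c1ccc(C)cc1 | intermediate
4 | 4,7-dimethoxyindan-2-one | COc1ccc(OC)c2c1CC(=O)C2 | intermediate
5 | methyl 4,4-dimethoxybutanoate | COC(=O)CCC(OC)OC | starting material
6 | 1-(4,4-dimethoxybutanoyl)-4,7-dimethoxyindan-2-one (enolised; indanone C1 is the future C4a) | COC(OC)CCC(=O)C1C(=O)Cc2c(OC)ccc(OC)c12 | intermediate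
7 | methacrolein (2-methylprop-2-enal) | CC(=C)C=O | starting material
8 | 1-(4,4-dimethoxybutanoyl)-4,7-dimethoxy-1-(2-methyl-3-oxopropyl)indan-2-one, quaternary carbon configured as C4a of 20, C11 epimers (not isolated) | COC(OC)CCC(=O)[C@@]1(CC(C)C=O)C(=O)Cc2c(OC)ccc(OC)c12 | intermediate
9 | bridged ketol: 4a-(4,4-dimethoxybutanoyl)-12-hydroxy-5,8-dimethoxy-11-methyl-4a,9-propano-bridged indan-9a-one, C4a and C9 as in 20, C11/C12 epimers | COC(OC)CCC(=O)[C@@]13CC(C)C(O)[C@@H](C1=O)c1c(OC)ccc(OC)c13 | intermediate
10 | C12 methanesulfonate of 9 (not isolated) | COC(OC)CCC(=O)[C@@]13CC(C)C(OS(C)(=O)=O)[C@@H](C1=O)c1c(OC)ccc(OC)c13 | intermediate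
11 | 4a-(4,4-dimethoxybutanoyl)-5,8-dimethoxy-11-methyl-4a,9-propeno-bridged indan-9a-one (C11=C12), C4a and C9 as in 20 | COC(OC)CCC(=O)[C@@]13CC(C)=C[C@@H](C1=O)c1c(OC)ccc(OC)c13 | intermediate
12 | S-ethyl 2-[4a-(4,4-dimethoxybutanoyl)-5,8-dimethoxy-11-methyl-4a,9-propeno-bridged indan-9a-ylidene]ethanethioate, E/Z mixture | COC(OC)CCC(=O)[C@@]13CC(C)=C[C@@H](C1=CC(=O)SCC)c1c(OC)ccc(OC)c13 | intermediate
13 | S-ethyl 2-[5,8-dimethoxy-11-methyl-4a-(4-oxobutanoyl)-4a,9-propeno-bridged indan-9a-ylidene]ethanethioate, E/Z mixture | O=CCCC(=O)[C@@]13CC(C)=C[C@@H](C1=CC(=O)SCC)c1c(OC)ccc(OC)c13 | intermediate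
14 | S-ethyl 2-[5,8-dimethoxy-11-methyl-1,4-dioxo-4a,9-propeno-bridged 1,2,3,4,4a,9a-hexahydrofluoren-9a-yl]ethanethioate, all three stereocentres as in 20 (C1 carbonyl syn to the arene) | CCSC(=O)C[C@@]12C(=O)CCC(=O)[C@@]13CC(C)=C[C@@H]2c1c(OC)ccc(OC)c13 | intermediate
15 | 2-[5,8-dimethoxy-11-methyl-1,4-dioxo-4a,9-propeno-bridged 1,2,3,4,4a,9a-hexahydrofluoren-9a-yl]acetaldehyde, stereocentres as in 20 | O=CC[C@@]12C(=O)CCC(=O)[C@@]13CC(C)=C[C@@H]2c1c(OC)ccc(OC)c13 | intermediate
16 | 5,8-dimethoxy-11-methyl-9a-prenyl-4a,9-propeno-bridged 2,3,4a,9a-tetrahydrofluorene-1,4-dione, stereocentres as in 20 | CC(C)=CC[C@@]12C(=O)CCC(=O)[C@@]13CC(C)=C[C@@H]2c1c(OC)ccc(OC)c13 | intermediate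
17 | 1,4-bis(trimethylsilyloxy)-1,3-diene derived from 16 (not isolated) | CC(C)=CC[C@@]12C(O[Si](C)(C)C)=CC=C(O[Si](C)(C)C)[C@@]13CC(C)=C[C@@H]2c1c(OC)ccc(OC)c13 | intermediate
18 | 5,8-dimethoxy-11-methyl-9a-prenyl-4a,9-propeno-bridged 4a,9a-dihydrofluorene-1,4-dione (dimethyl ether of 20) | CC(C)=CC[C@@]12C(=O)C=CC(=O)[C@@]13CC(C)=C[C@@H]2c1c(OC)ccc(OC)c13 | intermediate
19 | 11-methyl-9a-prenyl-4a,9-propeno-bridged 4a,9a-dihydrofluorene-1,4,5,8-tetraone, stereocentres as in 20 | CC(C)=CC[C@@]12C(=O)C=CC(=O)[C@@]13CC(C)=C[C@@H]2C1=C3C(=O)C=CC1=O | intermediate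
20 | (4aR,9R,9aS)-5,8-dihydroxy-11-methyl-9a-prenyl-4a,9-propeno-bridged 4a,9a-dihydrofluorene-1,4-dione (CNP0166383.1) | CC(C)=CC[C@@]12C(=O)C=CC(=O)[C@@]13CC(C)=C[C@@H]2c1c(O)ccc(O)c13 | target

## Step count and least certain steps

Total: 13 steps. Longest linear sequence: 13 steps (the route is linear from 1; 5 and 7 are used as purchased).

Step 4 (key step). The most likely failure is insufficient facial discrimination in the C4a–C10 bond formation: the diketonate of 6 is flat and highly stabilised, and methacrolein has no β-substituent to help the catalyst. Retro-Michael/Michael equilibration of 8 before the aldol traps it would also erode the enantiomeric purity, and O-cyclisation to a lactol or aldolisation through C3 would divert material. Fallback, starting from 6 and rejoining at 11: alkylate 6 at C4a under chiral quaternary-ammonium phase-transfer catalysis with (Z)-3-bromo-1-iodo-2-methylprop-1-ene F2, made with PBr3 from (Z)-3-iodo-2-methylprop-2-en-1-ol F1 (propargyl alcohol, MeMgBr/CuI, then I2). This gives 1-(4,4-dimethoxybutanoyl)-1-[(Z)-3-iodo-2-methylprop-2-enyl]-4,7-dimethoxyindan-2-one F3. A palladium-catalysed intramolecular α-alkenylation of the ring ketone enolate at C9 (Pd(PPh3)4, t-BuOK, THF) then closes ring D with the C11=C12 bond already in place and gives 11 directly, bypassing the ketol and step 5.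

Step 8. Addition of the bulky acyl-anion equivalent to a β,β-disubstituted acceptor next to quaternary C4a may be too slow, leaving the aldehyde to self-condense, and discrimination between the benzo and propeno faces of C9a may be incomplete. Fallback, from 13 to 14 with no new compound (F0): thiol-catalysed radical hydroacylation (tert-dodecanethiol 0.3 equiv, 1,1′-azobis(cyclohexanecarbonitrile), PhCl, 100 °C). The small, nucleophilic acyl radical undergoes 6-exo addition to the electron-poor C9a=C1′ bond with an early transition state, and the thiol returns hydrogen to C1′.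

Step 6. Carbonyl addition at the hindered bridging ketone may be sluggish, and the phosphonate anion may instead be consumed by enolisation of, or attack at, the C4 ketone. Fallback, from 11 to 12: add the lithium enolate of S-ethyl thioacetate (LDA, THF, −78 °C) to the C9a ketone to give the tertiary β-hydroxy thioester F4, S-ethyl 2-[4a-(4,4-dimethoxybutanoyl)-9a-hydroxy-5,8-dimethoxy-11-methyl-4a,9-propeno-bridged indan-9a-yl]ethanethioate F4, and dehydrate it (SOCl2, pyridine, 0 °C) to 12.

Step 5. Part of the epimer mixture may lack a C11–H anti-periplanar to the C12 leaving group, leading to slow elimination or substitution, and retro-aldol may intervene during sulfonylation. Fallback, from 9 to 11: convert 9 to the S-methyl xanthate F5, the O-(C12) S-methyl dithiocarbonate of 9 F5 (DBU, CS2, then MeI), and pyrolyse it (o-dichlorobenzene, 160 °C). This Chugaev syn-elimination serves the epimers that E2 cannot and can still only form the C11=C12 alkene.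

Step 13. Over-reduction of the ring A C2=C3 bond by dithionite, or air re-oxidation of the hydroquinone during isolation, may occur. Fallback, from 16 to 20: carry out the redox deprotection before ring A is desaturated.
- Oxidise 16 with (NH4)2Ce(NO3)6 to the ring C quinone of 16, F6.
- Reduce with Na2S2O4 to the 5,8-dihydroxy analogue of 16, F7; no enedione is present at this stage.
- Silylate (TBSCl, imidazole, DMF) to the 5,8-bis(tert-butyldimethylsilyl) ether of F7, F8.
- Desaturate with 2-iodoxybenzoic acid (DMSO, 70 °C) to the 5,8-bis(tert-butyldimethylsilyl) ether of 20, F9.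
- Remove the silyl groups with HF·pyridine (THF, 0 °C) to give 20.

## Further compounds

F1 | step 4 | (Z)-3-iodo-2-methylprop-2-en-1-ol | OC/C(C)=C\I
F2 | step 4 | (Z)-3-bromo-1-iodo-2-methylprop-1-ene | BrC/C(C)=C\I
F3 | step 4 | 1-(4,4-dimethoxybutanoyl)-1-[(Z)-3-iodo-2-methylprop-2-enyl]-4,7-dimethoxyindan-2-one, quaternary carbon as C4a of 20 | COC(OC)CCC(=O)[C@@]1(C/C(C)=C\I)C(=O)Cc2c(OC)ccc(OC)c12
F0 | step 8 | none | none
F4 | step 6 | S-ethyl 2-[4a-(4,4-dimethoxybutanoyl)-9a-hydroxy-5,8-dimethoxy-11-methyl-4a,9-propeno-bridged indan-9a-yl]ethanethioate | COC(OC)CCC(=O)[C@@]13CC(C)=C[C@@H](C1(O)CC(=O)SCC)c1c(OC)ccc(OC)c13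
F5 | step 5 | O-(C12) S-methyl dithiocarbonate of 9 | COC(OC)CCC(=O)[C@@]13CC(C)C(OC(=S)SC)[C@@H](C1=O)c1c(OC)ccc(OC)c13
F6 | step 13 | ring C quinone of 16 | CC(C)=CC[C@@]12C(=O)CCC(=O)[C@@]13CC(C)=C[C@@H]2C1=C3C(=O)C=CC1=O
F7 | step 13 | 5,8-dihydroxy analogue of 16 | CC(C)=CC[C@@]12C(=O)CCC(=O)[C@@]13CC(C)=C[C@@H]2c1c(O)ccc(O)c13
F8 | step 13 | 5,8-bis(tert-butyldimethylsilyl) ether of F7 | CC(C)=CC[C@@]12C(=O)CCC(=O)[C@@]13CC(C)=C[C@@H]2c1c(O[Si](C)(C)C(C)(C)C)ccc(O[Si](C)(C)C(C)(C)C)c13
F9 | step 13 | 5,8-bis(tert-butyldimethylsilyl) ether of 20 | CC(C)=CC[C@@]12C(=O)C=CC(=O)[C@@]13CC(C)=C[C@@H]2c1c(O[Si](C)(C)C(C)(C)C)ccc(O[Si](C)(C)C(C)(C)C)c13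
A1 | alternative 1 | 2-prenyl-1,4-benzoquinone | CC(C)=CCC1=CC(=O)C=CC1=O
A2 | alternative 1 | (E)-1,4-dimethoxy-2-(3-methylbuta-1,3-dienyl)benzene | COc1ccc(OC)c(/C=C/C(C)=C)c1
A3 | alternative 1 | endo Diels–Alder adduct: cis-fused 5-(2,5-dimethoxyphenyl)-7-methyl-4a-prenyl-4a,5,8,8a-tetrahydronaphthalene-1,4-dione | CC(C)=CC[C@@]12C(=O)C=CC(=O)[C@@H]1CC(C)=C[C@@H]2c1c(OC)ccc(OC)c1
A4 | alternative 2 | (Z)-4-(4-hydroxy-1,5,8-trimethoxy-9H-fluoren-9-yl)-2-methylbut-2-enyl methyl carbonate (racemic at C9) | COC(=O)OC/C(C)=C\C1c2c(OC)ccc(OC)c2-c2c(O)ccc(OC)c12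
A5 | alternative 2 | 1,5,8-trimethoxy-11-methyl-4a,9-propeno-bridged 4a,9-dihydrofluoren-4-one (dearomatised dienone) | COC1=C2[C@@H]3C=C(C)C[C@@]2(C(=O)C=C1)c1c(OC)ccc(OC)c13
A6 | alternative 3 | 2-[3,6-dimethoxy-2-((E)-3-methylbuta-1,3-dienyl)phenyl]-3-prenyl-1,4-benzoquinone | CC(C)=CCC1=C(C(=O)C=CC1=O)c1c(OC)ccc(OC)c1/C=C/C(C)=C
A7 | alternative 3 | C9a epimer of 18 | CC(C)=CC[C@]12C(=O)C=CC(=O)[C@@]13CC(C)=C[C@@H]2c1c(OC)ccc(OC)c13
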